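It is impossible to draw the teal curve of starting material with one first-order constant.

| setting | teal | red | grey | green | violet |
|---|---|---|---|---|---|
| starting material | 0.500 M | 0.200 M | 0.500 M | 0.500 M | 0.500 M |
| partner | 1.50 M | 1.20 M | 2.20 M | 1.50 M | 1.50 M |
| catalyst | 0.0100 M | 0.0100 M | 0.0100 M | 0.0100 M | 0.00330 M |
| product |  |  |  | 0.250 M |  |
| time |  |  |  |  | 51 min |

- teal run (time / min: [starting material] / M): 10: 0.367; 20: 0.286; 31: 0.241; 41: 0.209; 51: 0.202
- red run (time / min: [starting material] / M): 10: 0.149; 20: 0.119; 31: 0.099; 41: 0.094; 51: 0.083
- grey run (time / min: [starting material] / M): 10: 0.345; 20: 0.255; 31: 0.195; 41: 0.162; 51: 0.136
- green run (time / min: [starting material] / M): 10: 0.367; 20: 0.287; 31: 0.235; 41: 0.215; 51: 0.195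

(scatter of a reading: 0.004 M)

- Overall: starting material + partner -> product, with catalyst as catalyst.
- Constant volume, constant temperature.
- What is held in complexes is read along with the free species.
- An order is taken over about fifteen percent of the charge, up and down.

* reaction order in [partner] at the outset, round the charge of the teal run, defined at two percent of the starting material turned into product
* reaction order in [starting material] at the outset, round the charge of the teal run, defined at two percent of the starting material turned into product (one fixed amount of product, the same in the runs compared)
* starting material in the violet run at 51 min, as a share of the starting material charged

I work with the fraction left: S is the starting material present, and L is the natural logarithm of its charge over S, so the slope of L against time is the pseudo-first-order constant of the moment. In the teal run that slope is 0.0309 min⁻¹ over the first 10 min, but 0.00883 min⁻¹ from 31 min to 51 min, so the early slope is steeper by a factor of 3.50. From 10 min to 20 min the slope already reads 0.0249 min⁻¹, so the bending is under way in the first readings, and S reads 0.202 M at 51 min, with L at 0.906. This last figure is the teal clock integral, the pseudo-first-order constant summed over 51 min at the teal catalyst charge, and I carry it forward.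

The red run, charged with 0.200 M of starting material against 0.500 M in teal, reaches L of 0.879 at 51 min. So I read the fall of the slope as following the clock and not the turnover, and I take the order in starting material as one. The green run, charged with 0.250 M of product, reads 0.195 M at 51 min, so I set product aside. At 10 min the grey run has L of 0.371 against 0.309 in teal, which gives a partner order of 0.476, a reading over a wide step in partner.

The violet run differs from teal in its catalyst, charged at 0.330 of the teal amount. Taking the rate as first order in catalyst, I scale the integral to 0.299, which leaves 74.2% of the starting material at 51 min.

The forecast gives a partner order of 0.5, an order in starting material of 0.97 and 71% left in violet, lower than my share, and it reasons that “the decay follows clock time rather than turnover, so the catalyst is dying”.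

The flask gives a partner order of 0.40, an order in starting material of 1.0, and 71.4% left in violet.

    catalyst + partner ⇌ catalyst-reagent complex, settled at all times (1.080 L mol⁻¹)
    catalyst-reagent complex + starting material → product + catalyst (9.960 L mol⁻¹ min⁻¹)
    2 partner ⇌ idle reagent dimer, settled at all times (2.140 L mol⁻¹)
    partner → lost reagent (0.1020 min⁻¹)

As an integral, the violet result is 0.337, larger than the 0.299 scaled from the teal 0.906. The passing of partner into lost reagent is what holds the violet integral down. The simulated violet run with that passing taken away leaves 57.2%, an integral of 0.559, so the loss costs violet 0.222 of L by 51 min.

The data come from a simulation with constants of no real substance, and the scatter is random.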